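The data are simulated on assumed constants, and the scatter is random.

I decide to read these flasks by one ratio and not by how much they make.

common to all: E 0.30 M; L 0.30 M; X 15 mM (in portions, 3)
- ash: J 0.36 M; temperature −25 °C; run made earlier; portions every 15 s
- elm: J 1.8 M; temperature −10 °C; run made earlier; portions every 15 s
- amber: J 0.600 M; at −20 °C until 1.5 min, from then on at 0 °C; the portions of X follow each other after 15 s, the first at the start; time 8.0 min
- green: J 2.00 M; at 0 °C throughout; the portions of X follow each other after 15 s, the first at the start; time 8.0 min

- ash (time / min: G / %, Z / %): 1.00: 2.0, 0.3; 2.00: 3.7, 0.8; 3.00: 5.1, 0; 4.00: 6.0, 0.8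
- elm (time / min: G / %, Z / %): 0.667: 9.6, 0; 1.33: 16.9, 1.6; 2.00: 19.1, 0.3; 2.50: 18.8, 0.7

(each reading ± 0.5 percentage points)

- X is single-handed; E and L are mirror images of each other, charged as a racemate, each of them at the stated concentration
- what may be going on: J + X + E -> X + G; J + X + L -> X + Z; X -> Q; E <-> L
- an excess is the difference of the two amounts in percent of their sum
- an excess is below zero if the other one leads

- the flask that ends with the higher excess of G over Z, or "neither" when 2 percentage points or less lies between them (amber / green / neither)
- excess of G over Z at the end, amber
- excess of G over Z at the end, green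

One thing looks wrong at first. At their last readings elm holds 3.13 times as much G as ash, 18.8 % against 6.0 %, yet its Z reads 0.7 %, less than the 0.8 % in ash.

I write the rates as the possible equations give them: G forms at kG·cJ·cX·cE and Z at kZ·cJ·cX·cL. Dividing one by the other removes cJ, cX and the clock, so while cE and cL stay alike, the integral is simply Z = split·G. The split is the Z made per G made, and its inverse is the selectivity factor. I read it from the summed elm readings as 0.0404, a factor of 24.8, and it carries their scatter. Ash and elm differ in temperature and in cJ, and their readings resolve no change of it, so I hold it fixed.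

For ash this split gives Z 0.242 % beside its last G, and the reading stands 1.12 scatters above that. So the odd pair stands within what the scatter of a reading allows. The excess is (1 − split)/(1 + split), which gives me 92.2 % in amber and in green alike, as long as cE and cL stay alike in each.

The forecast says 91 % for amber, 90 % for green, and neither: “Excess is therefore about 90% in both flasks”. My figure stands higher than both, but I give the same verdict.

The flasks end at 93.8 % in amber and 93.9 % in green, so the answer is neither, though green holds G 12.4 % and amber 7.75 % at 8.00 min.

    J + X + E → X + G (k = 0.230 M⁻² s⁻¹, Ea = 41.0 kJ mol⁻¹)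
    J + X + L → X + Z (k = 0.00710 M⁻² s⁻¹, Ea = 41.0 kJ mol⁻¹)
    X → Q (k = 0.00670 s⁻¹, Ea = 79.0 kJ mol⁻¹)
    E ⇌ L (k = 0.0100 s⁻¹, Ea = 64.0 kJ mol⁻¹)
    (constants at −20 °C)

The neighbour is amber read at 2.0 min, and it holds G 7.66 %. My split puts Z beside that at 0.309 % and the excess at 92.2 %. The flask holds Z 0.245 %, and its excess is 93.8 %.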